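**Assumption:** the target has no stereocentre, so there is no enantiomer to select and the route delivers the single achiral compound. The one stereocentre that appears on the way (C3 of compound 5) is formed as a racemate and is erased in step 3. Compounds 1, 2 and 8 are catalogue chemicals.

**Retrosynthetic overview** (written in forward order so the numbers run upwards)
1. C–O bond: phenol-aldehyde 1 + bromoketone 2 give keto-aldehyde 3. Rings A and B and C2 are bought in, and no ring is made here.
2. Key C3–C4 bond: the aldehyde carbon of 3 is made nucleophilic as Breslow intermediate 4 (an acyl anion equivalent) and closes onto the aryl ketone carbon to give ketol 5. This forms the pyranone ring C, the only ring built in the route.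
3. Ketol 5 loses water to isoflavone 6 (ring C becomes the chromone), then all four O-methyls are removed to give tetraphenol 7, in one pot.
4. Tetraphenol 7 + prenyl bromide 8 give target 9 by alkylation of the most acidic 7-OH.

**Route**

Step 1
Reactants: 1 phenol-aldehyde (2-hydroxy-4,6-dimethoxybenzaldehyde); 2 bromoketone (2-bromo-1-(2,4-dimethoxyphenyl)ethan-1-one)
Product: 3 keto-aldehyde (2-[2-(2,4-dimethoxyphenyl)-2-oxoethoxy]-4,6-dimethoxybenzaldehyde)
Conditions: K2CO3 (1.2 equiv), DMF, 0 °C → rt
Reagents that add atoms: none
Why: Williamson ether synthesis, in which the only phenol of 1 is deprotonated by carbonate and displaces the primary α-keto bromide of 2 by SN2; the temperature is kept at or below rt so the product does not go on to the Rap–Stoermer benzofuran.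

Step 2
Reactants: 3 keto-aldehyde
Product: 5 ketol (racemic 3-hydroxy-5,7-dimethoxy-3-(2,4-dimethoxyphenyl)-2,3-dihydro-4H-chromen-4-one), via Breslow intermediate 4 (not isolated)
Conditions: 3-benzyl-5-(2-hydroxyethyl)-4-methylthiazolium chloride (20 mol %), DBU (15 mol %), t-BuOH, 40 °C, Ar, 0.05 M
Reagents that add atoms: none
Why: NHC-catalysed intramolecular crossed aldehyde–ketone benzoin reaction, in which the thiazol-2-ylidene adds to the aldehyde to give Breslow intermediate 4, whose former carbonyl carbon attacks the tethered aryl ketone in a 6-exo closure and releases the carbene, so that two carbonyl carbons (C4 and C3) are joined and ring C is formed; C3 is formed racemic and is removed in step 3, and the step is an isomerisation with no by-product.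

Step 3
Reactants: 5 ketol
Product: 7 tetraphenol 2′-hydroxygenistein (5,7-dihydroxy-3-(2,4-dihydroxyphenyl)-4H-chromen-4-one), via tetramethoxyisoflavone 6 (not isolated)
Conditions: BBr3 (10 equiv), CH2Cl2, −78 °C → rt; then H2O
Reagents that add atoms: none
Why: Lewis-acid E1 dehydration followed by BBr3 aryl methyl ether cleavage, in which BBr3 first ionises the tertiary 3-OH (cation stabilised by the 2,4-dimethoxyphenyl group) and loss of H-2 gives the conjugated isoflavone 6, whose four ArO–CH3 bonds are then cut by bromide (SN2 at methyl) and the aryl borates hydrolysed on work-up; this erases the C3 stereocentre.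

Step 4
Reactants: 7 tetraphenol 2′-hydroxygenistein; 8 prenyl bromide (1-bromo-3-methylbut-2-ene, 1.05 equiv)
Product: 9 target (5-hydroxy-3-(2,4-dihydroxyphenyl)-7-[(3-methylbut-2-en-1-yl)oxy]-4H-chromen-4-one)
Conditions: K2CO3 (1.05 equiv), DMF, 0 °C → rt
Reagents that add atoms: none
Why: Williamson O-alkylation under pKa control, in which one equivalent of weak base ionises only the 7-OH (vinylogous acid, pKa about 7, against about 9–10 for the 2′- and 4′-OH and a chelated 5-OH), so the allylic bromide is taken up at O-7 by SN2.

**Compound list**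
1 | 2-hydroxy-4,6-dimethoxybenzaldehyde | COc1cc(O)c(C=O)c(OC)c1 | starting material
2 | 2-bromo-1-(2,4-dimethoxyphenyl)ethan-1-one | COc1ccc(C(=O)CBr)c(OC)c1 | starting material
3 | 2-[2-(2,4-dimethoxyphenyl)-2-oxoethoxy]-4,6-dimethoxybenzaldehyde | COc1cc(OC)c(C=O)c(OCC(=O)c2ccc(OC)cc2OC)c1 | intermediate
4 | Breslow intermediate: enaminol in which the former CHO carbon of 3 carries OH and is double-bonded to C2 of a 3-benzyl-5-(2-hydroxyethyl)-4-methyl-2,3-dihydrothiazole ring (alkene geometry not defined) | OC(=C1SC(CCO)=C(C)N1Cc1ccccc1)c1c(OC)cc(OC)cc1OCC(=O)c1ccc(OC)cc1OC | intermediate (not isolated)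
5 | racemic 3-hydroxy-5,7-dimethoxy-3-(2,4-dimethoxyphenyl)-2,3-dihydro-4H-chromen-4-one | COc1cc(OC)c2c(c1)OCC(O)(c1ccc(OC)cc1OC)C2=O | intermediate
6 | 5,7-dimethoxy-3-(2,4-dimethoxyphenyl)-4H-chromen-4-one | COc1cc(OC)c2c(=O)c(-c3ccc(OC)cc3OC)coc2c1 | intermediate (not isolated)
7 | 5,7-dihydroxy-3-(2,4-dihydroxyphenyl)-4H-chromen-4-one (2′-hydroxygenistein) | Oc1cc(O)c2c(=O)c(-c3ccc(O)cc3O)coc2c1 | intermediate
8 | 1-bromo-3-methylbut-2-ene (prenyl bromide) | CC(C)=CCBr | starting material
9 | 5-hydroxy-3-(2,4-dihydroxyphenyl)-7-[(3-methylbut-2-en-1-yl)oxy]-4H-chromen-4-one (achiral) | CC(C)=CCOc1cc(O)c2c(=O)c(-c3ccc(O)cc3O)coc2c1 | target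

**Totals**
Total step count: 4. Longest linear sequence: 4 (the route is linear; 1, 2 and 8 are purchased).

**Three steps most likely to fail, with fallbacks**

Step 2 is the riskiest. The aldehyde is flanked by two ortho alkoxy groups and is electron-rich, so carbene addition is slow. The acceptor is an electron-rich aryl ketone. The base can also trigger the competing aldol (Rap–Stoermer) path to a 2-aroylbenzofuran. The fallback sets out from 3 and replaces the catalytic redox-neutral closure by a reductive ketyl coupling followed by re-oxidation. SmI2 (2.2 equiv, THF, t-BuOH, −78 °C → rt) effects the intramolecular pinacol cyclisation to 5,7-dimethoxy-3-(2,4-dimethoxyphenyl)chromane-3,4-diol F1, obtained as a racemic diastereomer mixture. IBX (DMSO, rt) then oxidises only the secondary benzylic 4-OH, since the tertiary 3-OH cannot be oxidised, and the sequence comes back to the route at 5.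

Step 4 is second. Alkylation at 4′-O or 2′-O, dialkylation, or C-prenylation at C6/C8 may erode the yield. The fallback sets out from 7 and controls the site with protecting groups instead of pKa. Ac2O/pyridine gives 5,7-diacetoxy-3-(2,4-diacetoxyphenyl)-4H-chromen-4-one F2. PhSH/imidazole (NMP, 0 °C) removes only the most activated 7-O-acetyl to give 5-acetoxy-3-(2,4-diacetoxyphenyl)-7-hydroxy-4H-chromen-4-one F3. A Mitsunobu etherification with 3-methylbut-2-en-1-ol (PPh3, DIAD, THF, 0 °C) gives 5-acetoxy-3-(2,4-diacetoxyphenyl)-7-[(3-methylbut-2-en-1-yl)oxy]-4H-chromen-4-one F4. K2CO3 (cat.)/MeOH at rt removes the three acetates and comes back at 9.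

Step 3 is third. The one-pot dehydration plus fourfold demethylation may stop at partly methylated isoflavones, or the ketol may rearrange under the Lewis acid. The fallback sets out from 5 and separates the two events with different mechanisms. SOCl2/pyridine (CH2Cl2, 0 °C, chlorosulfite elimination) gives the isoflavone 6, which is isolated. Demethylation is then done without a Lewis acid in molten pyridinium chloride (190 °C, chloride SN2 at methyl) and comes back at 7. This fallback makes no compound outside the list (none F0).

**Further compounds**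
F1 | step 2 | 5,7-dimethoxy-3-(2,4-dimethoxyphenyl)chromane-3,4-diol (racemic, diastereomer mixture) | COc1cc(OC)c2c(c1)OCC(O)(c1ccc(OC)cc1OC)C2O
F0 | step 3 | none | none
F2 | step 4 | 5,7-diacetoxy-3-(2,4-diacetoxyphenyl)-4H-chromen-4-one | CC(=O)Oc1cc(OC(C)=O)c2c(=O)c(-c3ccc(OC(C)=O)cc3OC(C)=O)coc2c1
F3 | step 4 | 5-acetoxy-3-(2,4-diacetoxyphenyl)-7-hydroxy-4H-chromen-4-one | Oc1cc(OC(C)=O)c2c(=O)c(-c3ccc(OC(C)=O)cc3OC(C)=O)coc2c1
F4 | step 4 | 5-acetoxy-3-(2,4-diacetoxyphenyl)-7-[(3-methylbut-2-en-1-yl)oxy]-4H-chromen-4-one | CC(C)=CCOc1cc(OC(C)=O)c2c(=O)c(-c3ccc(OC(C)=O)cc3OC(C)=O)coc2c1
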